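Moracin Q is disconnected at the benzo ring (ring A) of the benzofuran, which is built from acyclic pieces. O–C7a, C7–H, C6–OH and C5–OMe form a 1,3-dioxygenated four-carbon chain ending in a methoxylated carbon, the pattern of methyl 4-methoxyacetoacetate. C3a and C4 each carry a carbon substituent, like the two ends of an alkyne. A Diels–Alder reaction of the bis(silyl enol ether) of that keto ester with a prenylated ynoate, followed by aromatization, should therefore deliver the pentasubstituted arene in one operation. The ester then becomes C3 of the furan by an intramolecular Wittig reaction, and the prenyl group becomes the isopropyl ketone by epoxide rearrangement.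

Key step: step 4

Assumption: the double bonds of 2 and 3 are written as Z; geometric mixtures would serve equally, because neither geometry survives the aromatization in step 4. Compounds 7 and 17 carry only transient stereocentres and are handled as stereoisomer mixtures; the target has no stereocentre.

Step 1
Reactants: 1 methyl 4-methoxyacetoacetate (methyl 4-methoxy-3-oxobutanoate)
Product: 2 methyl (2Z)-4-methoxy-3-(trimethylsilyloxy)but-2-enoate
Conditions: TMSCl, Et3N, hexane, rt
Reagents that add atoms: chlorotrimethylsilane, C[Si](C)(C)Cl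
Why: Soft enolization and O-silylation of the β-keto ester (silyl enol ether formation) traps the enol that is already populated, and the geometry of this double bond is irrelevant because it becomes the central single bond of the diene.

Step 2
Reactants: 2 methyl (2Z)-4-methoxy-3-(trimethylsilyloxy)but-2-enoate
Product: 3 (1Z,3Z)-1,4-dimethoxy-1,3-bis(trimethylsilyloxy)buta-1,3-diene
Conditions: LiN(i-Pr)2, THF, –78 °C; then TMSCl, –78 °C → rt
Reagents that add atoms: chlorotrimethylsilane, C[Si](C)(C)Cl
Why: Kinetic γ-deprotonation of the β-silyloxy enoate by the lithium amide followed by O-silylation of the extended ester enolate (ketene silyl acetal formation) is the standard second stage of 1,3-bis(silyloxy)diene synthesis, and the moisture-sensitive diene is used crude.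

Step 3
Reactants: 4 methyl propiolate; 5 prenyl bromide (1-bromo-3-methylbut-2-ene)
Product: 6 methyl 6-methylhept-5-en-2-ynoate
Conditions: CuI (10 mol %), K2CO3, n-Bu4NI (10 mol %), DMF, rt
Reagents that add atoms: none
Why: Copper-catalysed alkynylation of an allylic halide, in which the copper acetylide formed from the acidic propiolate C–H and carbonate is alkylated at the primary carbon of prenyl bromide, should give the skipped enyne without a strong base that would isomerize it to the allenoate.

Step 4
Reactants: 3 (1Z,3Z)-1,4-dimethoxy-1,3-bis(trimethylsilyloxy)buta-1,3-diene; 6 methyl 6-methylhept-5-en-2-ynoate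
Product: 8 methyl 2,4-dihydroxy-5-methoxy-6-(3-methylbut-2-enyl)benzoate, via cyclohexadiene cycloadduct 7 (not isolated)
Conditions: 3 (2.5 equiv), toluene, 130 °C, sealed tube; then 1 M HCl, THF, 0 °C → rt
Reagents that add atoms: none
Why: The electron-rich diene 3 adds across the electron-poor triple bond of 6 in a normal-demand Diels–Alder reaction (an asynchronous [4+2] process; a stepwise Mukaiyama–Michael addition followed by Claisen-type closure would converge on the same adduct 7), and dilute acid then cleaves the mixed silyl methyl ketal with loss of methanol, hydrolyses the silyl enol ether and lets the dienone tautomerize to the arene. The closest known reaction type is the resorcylate synthesis from 1-alkoxy-1,3-bis(silyloxy)butadienes and acetylenic esters, which for ynoates activated by a single ester group is run thermally at 120–140 °C. The carbocycle is closed by intermolecular [4+2] cycloaddition, forming the two bonds that become C3a–C7a and C4–C5 of the benzofuran. No stereocentre remains, since the two sp3 carbons of 7 are planarized on aromatization, so the diene geometry does not matter. The selectivity needed is regiochemical and is secured by the polarization of both partners: the CH(OMe) terminus of 3, the vinylogous donor position of the ketene acetal, bonds to the β-carbon of the ynoate, which places the ester beside the ketal-derived hydroxyl and the prenyl group beside the methoxy group. The isolated trisubstituted alkene is no dienophile for this diene and has no ortho hydroxyl that could cyclize onto it during the acidic work-up.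

Step 5
Reactants: 8 methyl 2,4-dihydroxy-5-methoxy-6-(3-methylbut-2-enyl)benzoate
Product: 9 methyl 4-(benzyloxy)-2-hydroxy-5-methoxy-6-(3-methylbut-2-enyl)benzoate
Conditions: BnBr (1.05 equiv), K2CO3, acetone, 50 °C
Reagents that add atoms: benzyl bromide, BrCc1ccccc1
Why: Williamson ether synthesis in which the 2-hydroxyl, hydrogen-bonded to the ester carbonyl, stays unreactive toward one equivalent of benzyl bromide, so that only the 4-hydroxyl should be alkylated.

Step 6
Reactants: 9 methyl 4-(benzyloxy)-2-hydroxy-5-methoxy-6-(3-methylbut-2-enyl)benzoate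
Product: 10 5-(benzyloxy)-2-(hydroxymethyl)-4-methoxy-3-(3-methylbut-2-enyl)phenol
Conditions: LiAlH4, THF, 0 °C; then aq. potassium sodium tartrate
Reagents that add atoms: none
Why: Hydride reduction of the ester with LiAlH4 proceeds through the aluminium phenoxide and, kept at 0 °C, should stop at the salicyl alcohol without benzylic deoxygenation, leaving the benzyl ether and the alkene untouched.

Step 7
Reactants: 10 5-(benzyloxy)-2-(hydroxymethyl)-4-methoxy-3-(3-methylbut-2-enyl)phenol
Product: 11 {[4-(benzyloxy)-2-hydroxy-5-methoxy-6-(3-methylbut-2-enyl)phenyl]methyl}triphenylphosphonium bromide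
Conditions: PPh3·HBr (1.05 equiv), MeCN, rt → 50 °C
Reagents that add atoms: triphenylphosphine hydrobromide, [Br-].[PH+](c1ccccc1)(c1ccccc1)c1ccccc1
Why: Acid-assisted ionization of the electron-rich ortho-hydroxybenzyl alcohol and capture of the resulting ortho-quinone methide or benzylic cation by triphenylphosphine (SN1-type substitution) is the standard phosphonium salt synthesis for salicyl alcohols, and the weakly acidic reagent together with the excess of phosphine nucleophile should spare the prenyl alkene.

Step 8
Reactants: 12 3,5-bis(benzyloxy)benzoic acid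
Product: 13 3,5-bis(benzyloxy)benzoyl chloride
Conditions: (COCl)2, DMF (cat.), CH2Cl2, 0 °C → rt
Reagents that add atoms: oxalyl chloride, O=C(Cl)C(Cl)=O
Why: Acid chloride formation through the Vilsmeier-type chloroiminium species gives only gaseous by-products, so the crude chloride can be used directly.

Step 9
Reactants: 11 {[4-(benzyloxy)-2-hydroxy-5-methoxy-6-(3-methylbut-2-enyl)phenyl]methyl}triphenylphosphonium bromide; 13 3,5-bis(benzyloxy)benzoyl chloride
Product: 16 6-(benzyloxy)-2-[3,5-bis(benzyloxy)phenyl]-5-methoxy-4-(3-methylbut-2-enyl)-1-benzofuran, via aroyloxy phosphonium bromide 14 (not isolated), via phosphorus ylide 15 (not isolated)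
Conditions: Et3N (3 equiv), 13 (1.05 equiv), toluene, rt → reflux
Reagents that add atoms: none
Why: O-Acylation of the phenol gives 14, the amine then forms ylide 15, and an intramolecular Wittig reaction on the ester carbonyl closes the furan ring at C2=C3 with loss of triphenylphosphine oxide, the established route to 2-arylbenzofurans.

Step 10
Reactants: 16 6-(benzyloxy)-2-[3,5-bis(benzyloxy)phenyl]-5-methoxy-4-(3-methylbut-2-enyl)-1-benzofuran
Product: 17 6-(benzyloxy)-2-[3,5-bis(benzyloxy)phenyl]-4-[(3,3-dimethyloxiran-2-yl)methyl]-5-methoxy-1-benzofuran (racemic)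
Conditions: mCPBA (1.05 equiv), CH2Cl2, 0 °C
Reagents that add atoms: 3-chloroperoxybenzoic acid, OOC(=O)c1cccc(Cl)c1
Why: Prilezhaev epoxidation should be fastest at the electron-rich trisubstituted prenyl alkene, well ahead of the aromatic furan C2=C3 bond, and the single new stereocentre is formed as a racemate that the next step erases.

Step 11
Reactants: 17 6-(benzyloxy)-2-[3,5-bis(benzyloxy)phenyl]-4-[(3,3-dimethyloxiran-2-yl)methyl]-5-methoxy-1-benzofuran
Product: 18 1-{6-(benzyloxy)-2-[3,5-bis(benzyloxy)phenyl]-5-methoxy-1-benzofuran-4-yl}-3-methylbutan-2-one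
Conditions: BF3·OEt2 (0.2 equiv), CH2Cl2, –78 → –20 °C
Reagents that add atoms: none
Why: Meinwald rearrangement, in which the Lewis acid opens the epoxide at the tertiary carbon and a 1,2-hydride shift from the neighbouring CH gives the isopropyl ketone, is known for aryl prenyl epoxides flanked by a methoxy group, and no free ortho hydroxyl is present to trap the cation.

Step 12
Reactants: 18 1-{6-(benzyloxy)-2-[3,5-bis(benzyloxy)phenyl]-5-methoxy-1-benzofuran-4-yl}-3-methylbutan-2-one
Product: 19 moracin Q, 1-[2-(3,5-dihydroxyphenyl)-6-hydroxy-5-methoxy-1-benzofuran-4-yl]-3-methylbutan-2-one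
Conditions: H2 (1 atm), Pd/C, EtOAc–MeOH, rt
Reagents that add atoms: none
Why: Catalytic hydrogenolysis of the three benzyl ethers over Pd/C at ambient pressure should leave the aryl-conjugated benzofuran and the dialkyl ketone intact.

Compound list
1 | methyl 4-methoxyacetoacetate | COCC(=O)CC(=O)OC | starting material
2 | methyl (2Z)-4-methoxy-3-(trimethylsilyloxy)but-2-enoate | COC/C(O[Si](C)(C)C)=C/C(=O)OC | intermediate
3 | (1Z,3Z)-1,4-dimethoxy-1,3-bis(trimethylsilyloxy)buta-1,3-diene | CO/C(O[Si](C)(C)C)=C/C(O[Si](C)(C)C)=C/OC | intermediate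
4 | methyl propiolate | C#CC(=O)OC | starting material
5 | prenyl bromide (1-bromo-3-methylbut-2-ene) | CC(C)=CCBr | starting material
6 | methyl 6-methylhept-5-en-2-ynoate | COC(=O)C#CCC=C(C)C | intermediate
7 | methyl 3,6-dimethoxy-2-(3-methylbut-2-enyl)-4,6-bis(trimethylsilyloxy)cyclohexa-1,4-diene-1-carboxylate (cycloadduct, stereoisomer mixture, not isolated) | COC(=O)C1=C(CC=C(C)C)C(OC)C(O[Si](C)(C)C)=CC1(OC)O[Si](C)(C)C | intermediate
8 | methyl 2,4-dihydroxy-5-methoxy-6-(3-methylbut-2-enyl)benzoate | COC(=O)c1c(O)cc(O)c(OC)c1CC=C(C)C | intermediate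
9 | methyl 4-(benzyloxy)-2-hydroxy-5-methoxy-6-(3-methylbut-2-enyl)benzoate | COC(=O)c1c(O)cc(OCc2ccccc2)c(OC)c1CC=C(C)C | intermediate
10 | 5-(benzyloxy)-2-(hydroxymethyl)-4-methoxy-3-(3-methylbut-2-enyl)phenol | OCc1c(O)cc(OCc2ccccc2)c(OC)c1CC=C(C)C | intermediate
11 | {[4-(benzyloxy)-2-hydroxy-5-methoxy-6-(3-methylbut-2-enyl)phenyl]methyl}triphenylphosphonium bromide | [Br-].Oc1cc(OCc2ccccc2)c(OC)c(CC=C(C)C)c1C[P+](c1ccccc1)(c1ccccc1)c1ccccc1 | intermediate
12 | 3,5-bis(benzyloxy)benzoic acid | OC(=O)c1cc(OCc2ccccc2)cc(OCc2ccccc2)c1 | starting material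
13 | 3,5-bis(benzyloxy)benzoyl chloride | ClC(=O)c1cc(OCc2ccccc2)cc(OCc2ccccc2)c1 | intermediate
14 | {[2-{[3,5-bis(benzyloxy)benzoyl]oxy}-4-(benzyloxy)-5-methoxy-6-(3-methylbut-2-enyl)phenyl]methyl}triphenylphosphonium bromide (not isolated) | [Br-].O=C(Oc1cc(OCc2ccccc2)c(OC)c(CC=C(C)C)c1C[P+](c1ccccc1)(c1ccccc1)c1ccccc1)c1cc(OCc2ccccc2)cc(OCc2ccccc2)c1 | intermediate
15 | 5-(benzyloxy)-4-methoxy-3-(3-methylbut-2-enyl)-2-[(triphenylphosphoranylidene)methyl]phenyl 3,5-bis(benzyloxy)benzoate (ylide, not isolated) | O=C(Oc1cc(OCc2ccccc2)c(OC)c(CC=C(C)C)c1C=P(c1ccccc1)(c1ccccc1)c1ccccc1)c1cc(OCc2ccccc2)cc(OCc2ccccc2)c1 | intermediate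
16 | 6-(benzyloxy)-2-[3,5-bis(benzyloxy)phenyl]-5-methoxy-4-(3-methylbut-2-enyl)-1-benzofuran | COc1c(OCc2ccccc2)cc2oc(-c3cc(OCc4ccccc4)cc(OCc4ccccc4)c3)cc2c1CC=C(C)C | intermediate
17 | 6-(benzyloxy)-2-[3,5-bis(benzyloxy)phenyl]-4-[(3,3-dimethyloxiran-2-yl)methyl]-5-methoxy-1-benzofuran (racemic) | COc1c(OCc2ccccc2)cc2oc(-c3cc(OCc4ccccc4)cc(OCc4ccccc4)c3)cc2c1CC1OC1(C)C | intermediate
18 | 1-{6-(benzyloxy)-2-[3,5-bis(benzyloxy)phenyl]-5-methoxy-1-benzofuran-4-yl}-3-methylbutan-2-one | COc1c(OCc2ccccc2)cc2oc(-c3cc(OCc4ccccc4)cc(OCc4ccccc4)c3)cc2c1CC(=O)C(C)C | intermediate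
19 | moracin Q, 1-[2-(3,5-dihydroxyphenyl)-6-hydroxy-5-methoxy-1-benzofuran-4-yl]-3-methylbutan-2-one | COc1c(O)cc2oc(-c3cc(O)cc(O)c3)cc2c1CC(=O)C(C)C | target

Total step count: 12 steps.
Longest linear sequence: 10 steps, from 1 to 19 through steps 1, 2, 4, 5, 6, 7, 9, 10, 11 and 12.

Steps most likely to fail

Step 4. The cycloaddition may be too slow at temperatures the diene tolerates, because the dienophile is activated by one ester only and its β-carbon carries the prenyl methylene. Desilylation or silyl migration of 3 could then outpace ring formation. The fallback sets out from 6 and comes back at 10, and it raises the electrophilicity of the alkyne by exchanging the ester for an aldehyde. Reduction of 6 with i-Bu2AlH (CH2Cl2, –78 °C) should give 6-methylhept-5-en-2-yn-1-ol F1, and MnO2 (CH2Cl2, rt) should oxidize it to 6-methylhept-5-en-2-ynal F2. Acetylenic aldehydes are far better dienophiles than ynoates, so F2 and 3 should combine in toluene between rt and 60 °C, with the same regiochemistry, to the cyclohexadiene carbaldehyde adduct F3. Dilute HCl in THF should aromatize it to 2,4-dihydroxy-5-methoxy-6-(3-methylbut-2-enyl)benzaldehyde F4. Benzylation of the non-chelated hydroxyl (BnBr, K2CO3, acetone) would give 4-(benzyloxy)-2-hydroxy-5-methoxy-6-(3-methylbut-2-enyl)benzaldehyde F5, and NaBH4 (MeOH, 0 °C) should reduce it to salicyl alcohol 10, where the route continues with step 7.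

Step 7. Ionization of the very electron-rich benzylic alcohol under acid may be diverted before the phosphine captures the cation. Possible diversions are hydrobromination of the prenyl alkene, cation–olefin cyclization onto it, or self-alkylation at the free ring position. The fallback sets out from 10 and comes back at 14; it acylates first and introduces phosphorus by neutral SN2 chemistry. Phase-transfer acylation of the phenoxide with 13 (aq. NaOH, n-Bu4NHSO4 cat., CH2Cl2, 0 °C) should give 5-(benzyloxy)-2-(hydroxymethyl)-4-methoxy-3-(3-methylbut-2-enyl)phenyl 3,5-bis(benzyloxy)benzoate F6. An Appel reaction (CBr4, PPh3, CH2Cl2, 0 °C) should convert it to 5-(benzyloxy)-2-(bromomethyl)-4-methoxy-3-(3-methylbut-2-enyl)phenyl 3,5-bis(benzyloxy)benzoate F7, and PPh3 in toluene at 60 °C should give the phosphonium salt 14. Treated with Et3N in refluxing toluene as in step 9, 14 would close to 16.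

Step 11. After Lewis-acid opening of the epoxide, the tertiary cation may follow paths other than the hydride shift. These are migration of the benzylic carbon to give an aldehyde, attack by the nucleophilic C3 of the benzofuran, and fluoride capture; the Lewis acid may also loosen a benzyl ether. The fallback sets out from 16 and comes back at 18, without the epoxide. Hydroboration–oxidation of the prenyl alkene (BH3·THF, 1 equiv, THF, 0 °C; then NaBO3·4H2O, THF–H2O) should place the hydroxyl on the less substituted carbon and give 1-{6-(benzyloxy)-2-[3,5-bis(benzyloxy)phenyl]-5-methoxy-1-benzofuran-4-yl}-3-methylbutan-2-ol F8 as a racemate. Dess–Martin oxidation (NaHCO3, CH2Cl2, rt) should then give ketone 18.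

Further compounds
F1 | step 4 | 6-methylhept-5-en-2-yn-1-ol | OCC#CCC=C(C)C
F2 | step 4 | 6-methylhept-5-en-2-ynal | O=CC#CCC=C(C)C
F3 | step 4 | 3,6-dimethoxy-2-(3-methylbut-2-enyl)-4,6-bis(trimethylsilyloxy)cyclohexa-1,4-diene-1-carbaldehyde (stereoisomer mixture) | O=CC1=C(CC=C(C)C)C(OC)C(O[Si](C)(C)C)=CC1(OC)O[Si](C)(C)C
F4 | step 4 | 2,4-dihydroxy-5-methoxy-6-(3-methylbut-2-enyl)benzaldehyde | O=Cc1c(O)cc(O)c(OC)c1CC=C(C)C
F5 | step 4 | 4-(benzyloxy)-2-hydroxy-5-methoxy-6-(3-methylbut-2-enyl)benzaldehyde | O=Cc1c(O)cc(OCc2ccccc2)c(OC)c1CC=C(C)C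
F6 | step 7 | 5-(benzyloxy)-2-(hydroxymethyl)-4-methoxy-3-(3-methylbut-2-enyl)phenyl 3,5-bis(benzyloxy)benzoate | O=C(Oc1cc(OCc2ccccc2)c(OC)c(CC=C(C)C)c1CO)c1cc(OCc2ccccc2)cc(OCc2ccccc2)c1
F7 | step 7 | 5-(benzyloxy)-2-(bromomethyl)-4-methoxy-3-(3-methylbut-2-enyl)phenyl 3,5-bis(benzyloxy)benzoate | O=C(Oc1cc(OCc2ccccc2)c(OC)c(CC=C(C)C)c1CBr)c1cc(OCc2ccccc2)cc(OCc2ccccc2)c1
F8 | step 11 | 1-{6-(benzyloxy)-2-[3,5-bis(benzyloxy)phenyl]-5-methoxy-1-benzofuran-4-yl}-3-methylbutan-2-ol (racemic) | COc1c(OCc2ccccc2)cc2oc(-c3cc(OCc4ccccc4)cc(OCc4ccccc4)c3)cc2c1CC(O)C(C)C
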